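**Retrosynthetic overview**

1. Rings: A cyclohexene, B seven-membered enol lactone, C benzene, D quinone, E thiazine dioxide. Ring E is closed last: hypotaurine adds through sulfur to a para-quinone monoketal made from a ring D 1-naphthol, then nitrogen closes (C–S, then C–N).
2. Ring D comes from an aryne of ring C and furan: one [4+2] cycloaddition forms both bonds between ring C and the two future quinone carbonyl carbons. The 1,4-oxygen bridge is a temporary ring that acid opens to the naphthol.
3. Enabling feature: the two C=O carbons of ring D stand 1,4 to each other on two adjacent ring C carbons (furan α,α′-carbons plus aryne). These two ring C carbons are para to unequal partners, the carbon bearing the quaternary alkyl carbon and the carbon bearing the lactone C=O, so the two bridge C–O bonds ionise differently and fix where S and N go.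
4. Ring B: acid enol-lactonisation of a tert-butyl benzoate onto a masked α-formyl group. Ring A: 3-methylcyclohex-2-enone, with the quaternary stereocentre set by palladium-catalysed asymmetric conjugate addition of the ring C boronic acid, then α′-formylation (as acetal) and methyl installation through a vinyl triflate.
5. Order of ring formation: C (tert-butyl 4-hydroxybenzoate, carrying a SiMe3/OTf pair from step 2) → A attached → B → D → E.

Key step: step 11

Remark: locants of the A/B/C core follow dibenzo[c,e]oxepine (C-4a bears the lactone C=O, C-11a is the quaternary carbon bonded to C-11b, C-2/C-3 become the C/D fusion); the quaternary carbon is S in the target and in every compound with the C-7=C-7a enol double bond, and the same spatial arrangement reads R in 9 to 16.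

**Route**

Step 1
Reactants: 1 tert-butyl 4-hydroxybenzoate
Product: 2 tert-butyl 3-bromo-4-hydroxybenzoate
Conditions: NBS (1.0 equiv), MeCN, 0 → 23 °C
Reagents that add atoms: N-bromosuccinimide, O=C1CCC(=O)N1Br
Why: Electrophilic aromatic bromination; the phenol directs to its ortho position because the para position holds the ester, which should give the mono-bromide needed for the silyl shift.

Step 2
Reactants: 2 tert-butyl 3-bromo-4-hydroxybenzoate
Product: 5 tert-butyl 4-(trifluoromethanesulfonyloxy)-3-(trimethylsilyl)benzoate, via aryl silyl ether 3 (not isolated), via lithium phenoxide 4 (not isolated)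
Conditions: (Me3Si)2NH, THF, 65 °C, then evaporate; n-BuLi, THF, −78 °C; Tf2O, −78 → 0 °C
Reagents that add atoms: hexamethyldisilazane, C[Si](C)(C)N[Si](C)(C)C; trifluoromethanesulfonic anhydride, O=S(=O)(OS(=O)(=O)C(F)(F)F)C(F)(F)F
Why: O-silylation, bromine–lithium exchange and retro-Brook (1,3 O→C) silyl migration place SiMe3 ortho to the phenoxide, which is triflated in the same flask to the 2-silylaryl triflate aryne precursor; exchange at −78 °C should outrun attack on the tert-butyl ester.

Step 3
Reactants: 5 tert-butyl 4-(trifluoromethanesulfonyloxy)-3-(trimethylsilyl)benzoate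
Product: 6 tert-butyl 2-(4,4,5,5-tetramethyl-1,3,2-dioxaborolan-2-yl)-4-(trifluoromethanesulfonyloxy)-5-(trimethylsilyl)benzoate
Conditions: B2pin2 (1.0 equiv), [Ir(OMe)(cod)]2 (1.5 mol %), P[C6H3-3,5-(CF3)2]3 (6 mol %), octane, 80 °C
Reagents that add atoms: bis(pinacolato)diboron, CC1(C)OB(OC1(C)C)B1OC(C)(C)C(C)(C)O1
Why: Iridium-catalysed ester-directed ortho C–H borylation; the ester carbonyl binds the electron-poor phosphine–iridium boryl catalyst and should deliver boron to the one ortho C–H that is not flanked by SiMe3.

Step 4
Reactants: 6 tert-butyl 2-(4,4,5,5-tetramethyl-1,3,2-dioxaborolan-2-yl)-4-(trifluoromethanesulfonyloxy)-5-(trimethylsilyl)benzoate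
Product: 7 [2-(tert-butoxycarbonyl)-5-(trifluoromethanesulfonyloxy)-4-(trimethylsilyl)phenyl]boronic acid
Conditions: NaIO4 (3 equiv), NH4OAc (3 equiv), acetone–H2O, 23 °C
Reagents that add atoms: water, O
Why: Periodate glycol cleavage of the pinacol released by hydrolysis drives the boronate ester to the free boronic acid needed for transmetalation; no fluoride is used, so the silyl triflate stays intact.

Step 5
Reactants: 7 [2-(tert-butoxycarbonyl)-5-(trifluoromethanesulfonyloxy)-4-(trimethylsilyl)phenyl]boronic acid; 8 3-methylcyclohex-2-en-1-one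
Product: 9 tert-butyl 2-[(1R)-1-methyl-3-oxocyclohexyl]-4-(trifluoromethanesulfonyloxy)-5-(trimethylsilyl)benzoate
Conditions: Pd(OCOCF3)2 (5 mol %), (S)-t-BuPyOX [(S)-4-tert-butyl-2-(2-pyridyl)-4,5-dihydrooxazole] (6 mol %), H2O (5 equiv), ClCH2CH2Cl, 60 °C
Reagents that add atoms: none
Why: Palladium-catalysed asymmetric conjugate addition of an arylboronic acid to a β-substituted cyclic enone; the aryl–palladium pyridine-oxazoline complex inserts the enone on the face set by the (S)-tert-butyl oxazoline, the sense that gives R in 3-aryl-3-methylcyclohexanones, and protonolysis of the palladium enolate turns the catalyst over without zerovalent palladium that could attack the aryl triflate.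

Step 6
Reactants: 9 tert-butyl 2-[(1R)-1-methyl-3-oxocyclohexyl]-4-(trifluoromethanesulfonyloxy)-5-(trimethylsilyl)benzoate
Product: 10 tert-butyl 2-[(1R)-1-methyl-5-oxocyclohex-3-en-1-yl]-4-(trifluoromethanesulfonyloxy)-5-(trimethylsilyl)benzoate
Conditions: IBX (2.5 equiv), DMSO–fluorobenzene, 75 °C
Reagents that add atoms: none
Why: IBX dehydrogenation of a ketone to the enone; only the side away from the quaternary carbon has a β-hydrogen, so a single enone should form and over-oxidation to a dienone is impossible.

Step 7
Reactants: 10 tert-butyl 2-[(1R)-1-methyl-5-oxocyclohex-3-en-1-yl]-4-(trifluoromethanesulfonyloxy)-5-(trimethylsilyl)benzoate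
Product: 12 tert-butyl 2-[(1R)-6-(dimethoxymethyl)-1-methyl-5-oxocyclohex-3-en-1-yl]-4-(trifluoromethanesulfonyloxy)-5-(trimethylsilyl)benzoate (both C-6 epimers), via silyl dienol ether 11 (not isolated)
Conditions: LiN(i-Pr)2, Me3SiCl, THF, −78 °C; then HC(OMe)3, Me3SiOTf (10 mol %), CH2Cl2, −78 °C
Reagents that add atoms: chlorotrimethylsilane, C[Si](C)(C)Cl (silicon group carried in 11 only); trimethyl orthoformate, COC(OC)OC
Why: Kinetic α′-deprotonation of the enone (as with isophorone) gives the cross-conjugated silyl dienol ether, whose only nucleophilic carbon lies between C=O and the quaternary carbon, and a Mukaiyama-type addition to the dimethoxycarbenium ion installs the masked formyl group there; the new stereocentre is left unassigned because it becomes sp2 in step 10.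

Step 8
Reactants: 12 tert-butyl 2-[(1R)-6-(dimethoxymethyl)-1-methyl-5-oxocyclohex-3-en-1-yl]-4-(trifluoromethanesulfonyloxy)-5-(trimethylsilyl)benzoate
Product: 14 tert-butyl 2-[(1R)-2-(dimethoxymethyl)-1-methyl-3-(trifluoromethanesulfonyloxy)cyclohex-3-en-1-yl]-4-(trifluoromethanesulfonyloxy)-5-(trimethylsilyl)benzoate, via lithium enolate 13 (not isolated)
Conditions: LiBH(s-Bu)3 (L-Selectride), THF, −78 °C; then PhNTf2, −78 → 0 °C
Reagents that add atoms: N-phenylbis(trifluoromethanesulfonimide), O=S(=O)(N(c1ccccc1)S(=O)(=O)C(F)(F)F)C(F)(F)F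
Why: Conjugate reduction with enolate trapping; hydride adds to the unsubstituted β-carbon, so the enolate forms regiospecifically on the side away from the acetal-bearing carbon and is O-triflated to the vinyl triflate.

Step 9
Reactants: 14 tert-butyl 2-[(1R)-2-(dimethoxymethyl)-1-methyl-3-(trifluoromethanesulfonyloxy)cyclohex-3-en-1-yl]-4-(trifluoromethanesulfonyloxy)-5-(trimethylsilyl)benzoate
Product: 15 tert-butyl 2-[(1R)-2-(dimethoxymethyl)-1,3-dimethylcyclohex-3-en-1-yl]-4-(trifluoromethanesulfonyloxy)-5-(trimethylsilyl)benzoate
Conditions: Me2CuLi (from MeLi and CuI), THF, −20 → 0 °C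
Reagents that add atoms: lithium dimethylcuprate, [Li+].C[Cu-]C
Why: Organocuprate cross-coupling of a vinyl triflate; the cuprate should replace the vinyl triflate by methyl while the hindered aryl triflate, the tert-butyl ester and the acetal do not react.

Step 10
Reactants: 15 tert-butyl 2-[(1R)-2-(dimethoxymethyl)-1,3-dimethylcyclohex-3-en-1-yl]-4-(trifluoromethanesulfonyloxy)-5-(trimethylsilyl)benzoate
Product: 17 (11aS)-8,11a-dimethyl-5-oxo-3-(trimethylsilyl)-5,10,11,11a-tetrahydrodibenzo[c,e]oxepin-2-yl trifluoromethanesulfonate, via methoxy acylal 16 (not isolated)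
Conditions: TsOH·H2O (10 mol %), toluene, 80 °C, 5 Å molecular sieves
Reagents that add atoms: none
Why: Acid-catalysed enol-lactonisation (cyclodehydration of a masked aldehyde acid); the tert-butyl ester ionises at the alkyl–oxygen bond, the carboxyl group captures the oxocarbenium ion of the acetal to give the seven-membered acylal 16, and E1 loss of the second methanol toward the allylic C–H gives the conjugated dienol lactone, with the electron-poor aryl–silicon bond expected to resist protodesilylation.

Step 11
Reactants: 17 (11aS)-8,11a-dimethyl-5-oxo-3-(trimethylsilyl)-5,10,11,11a-tetrahydrodibenzo[c,e]oxepin-2-yl trifluoromethanesulfonate; 18 furan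
Product: 20 (11aS)-oxygen-bridged cycloadduct (lactone core whose C-2 and C-3 carry a fused 1,4-dihydro-1,4-epoxy ring; both bridgehead epimers), via aryne 19 (not isolated)
Conditions: CsF (3 equiv), furan (10 equiv), MeCN, 23 °C
Reagents that add atoms: none
Why: Fluoride attacks silicon of 17 and the aryl anion expels triflate to give aryne 19, whose strained in-plane π bond adds furan in a concerted [4+2] cycloaddition that forms both bonds between the adjacent ring C carbons C-2 and C-3 and the furan α-carbons, the future quinone carbonyl carbons. The closest known reaction type is the aryne–furan Diels–Alder reaction of 2-(trimethylsilyl)aryl triflates. Ring D is closed in the [4+2] mode, and with it the oxygen bridge of a 7-oxabicyclo[2.2.1]heptadiene, a temporary ring that is not in the target. The two new bridgehead stereocentres are cis by the geometry of the bridge; their sense relative to C-11a is not controlled and does not matter, because both are flattened in step 12. The step needs chemoselectivity for furan over the dienol ester and the lactone, which the excess of furan and the position of the aryne (meta and para to the ring B attachments, out of their reach) should secure; regioselectivity is not needed because furan is symmetric, and the place of N and S is decided in step 12, where the unequal para partners of C-2 and C-3 steer the opening of the bridge.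

Step 12
Reactants: 20 (11aS)-oxygen-bridged cycloadduct
Product: 21 (S)-naphthol lactone (ring D is a 1-naphthol ring; OH on the ring D carbon bonded to former C-2, the ring C carbon para to C-4a)
Conditions: CF3CO2H (2 equiv), CH2Cl2, 0 °C
Reagents that add atoms: none
Why: Acid-catalysed isomerisation of a 1,4-epoxy-1,4-dihydronaphthalene to a 1-naphthol; the bridge C–O bond should ionise at the bridgehead on C-3, whose benzylic cation is para to the alkyl-bearing C-11b and not para to the carbonyl-bearing C-4a, so after proton loss the hydroxyl stays on the carbon attached to C-2.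

Step 13
Reactants: 21 (S)-naphthol lactone
Product: 23 (S)-para-quinone monoketal (C=O on the ring D carbon bonded to former C-2; C(OMe)2 on the ring D carbon bonded to former C-3), via methoxynaphthol 22 (not isolated)
Conditions: PhI(OAc)2 (2.2 equiv), MeOH, 0 °C
Reagents that add atoms: methanol, CO
Why: Oxidative dearomatisation of a phenol with a hypervalent iodine diacetate in methanol (two two-electron oxidations) gives the para-quinone monoketal with the carbonyl at the former phenol carbon, which tells the two future quinone carbonyls apart; the naphthol should react far faster than the dienol ester.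

Step 14
Reactants: 23 (S)-para-quinone monoketal; 24 hypotaurine (2-aminoethanesulfinic acid)
Product: 28 CNP0348176.1 (S)-thiazinoquinone lactone, via sulfonyl methoxynaphthol 25 (not isolated), via sulfonylquinone 26 (not isolated), via aminohydroquinone 27 (not isolated)
Conditions: 24 (1.2 equiv), NaOAc–AcOH (pH 5), MeOH–H2O, 23 °C; then PhI(OAc)2 (1.1 equiv), MeCN–H2O, 0 °C; then NaHCO3 (to pH 8), air, 23 °C
Reagents that add atoms: water, O
Why: Sulfa-Michael addition of the sulfinate of zwitterionic hypotaurine (amine protonated at pH 5) to the only enone β-carbon, the one next to the ketal, and loss of methanol give 25; oxidative demethylation to sulfonylquinone 26, intramolecular aza-Michael addition on neutralisation and air oxidation of hydroquinone 27 then close the thiazine dioxide with S next to the carbonyl on former C-3 and N next to the carbonyl on former C-2, as in the target.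

**Compound list**

1 | tert-butyl 4-hydroxybenzoate | CC(C)(C)OC(=O)c1ccc(O)cc1 | starting material
2 | tert-butyl 3-bromo-4-hydroxybenzoate | CC(C)(C)OC(=O)c1ccc(O)c(Br)c1 | intermediate
3 | tert-butyl 3-bromo-4-[(trimethylsilyl)oxy]benzoate (aryl silyl ether) | CC(C)(C)OC(=O)c1ccc(O[Si](C)(C)C)c(Br)c1 | intermediate
4 | lithium 4-(tert-butoxycarbonyl)-2-(trimethylsilyl)phenolate | [Li+].CC(C)(C)OC(=O)c1ccc([O-])c([Si](C)(C)C)c1 | intermediate
5 | tert-butyl 4-(trifluoromethanesulfonyloxy)-3-(trimethylsilyl)benzoate | CC(C)(C)OC(=O)c1ccc(OS(=O)(=O)C(F)(F)F)c([Si](C)(C)C)c1 | intermediate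
6 | tert-butyl 2-(4,4,5,5-tetramethyl-1,3,2-dioxaborolan-2-yl)-4-(trifluoromethanesulfonyloxy)-5-(trimethylsilyl)benzoate | CC(C)(C)OC(=O)c1cc([Si](C)(C)C)c(OS(=O)(=O)C(F)(F)F)cc1B1OC(C)(C)C(C)(C)O1 | intermediate
7 | [2-(tert-butoxycarbonyl)-5-(trifluoromethanesulfonyloxy)-4-(trimethylsilyl)phenyl]boronic acid | CC(C)(C)OC(=O)c1cc([Si](C)(C)C)c(OS(=O)(=O)C(F)(F)F)cc1B(O)O | intermediate
8 | 3-methylcyclohex-2-en-1-one | CC1=CC(=O)CCC1 | starting material
9 | tert-butyl 2-[(1R)-1-methyl-3-oxocyclohexyl]-4-(trifluoromethanesulfonyloxy)-5-(trimethylsilyl)benzoate | CC(C)(C)OC(=O)c1cc([Si](C)(C)C)c(OS(=O)(=O)C(F)(F)F)cc1[C@]1(C)CCCC(=O)C1 | intermediate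
10 | tert-butyl 2-[(1R)-1-methyl-5-oxocyclohex-3-en-1-yl]-4-(trifluoromethanesulfonyloxy)-5-(trimethylsilyl)benzoate | CC(C)(C)OC(=O)c1cc([Si](C)(C)C)c(OS(=O)(=O)C(F)(F)F)cc1[C@]1(C)CC=CC(=O)C1 | intermediate
11 | tert-butyl 2-{(1R)-1-methyl-3-[(trimethylsilyl)oxy]cyclohexa-2,4-dien-1-yl}-4-(trifluoromethanesulfonyloxy)-5-(trimethylsilyl)benzoate (silyl dienol ether) | CC(C)(C)OC(=O)c1cc([Si](C)(C)C)c(OS(=O)(=O)C(F)(F)F)cc1[C@]1(C)CC=CC(O[Si](C)(C)C)=C1 | intermediate
12 | tert-butyl 2-[(1R)-6-(dimethoxymethyl)-1-methyl-5-oxocyclohex-3-en-1-yl]-4-(trifluoromethanesulfonyloxy)-5-(trimethylsilyl)benzoate (both C-6 epimers) | CC(C)(C)OC(=O)c1cc([Si](C)(C)C)c(OS(=O)(=O)C(F)(F)F)cc1[C@]1(C)CC=CC(=O)C1C(OC)OC | intermediate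
13 | lithium enolate from 1,4-reduction of 12 (cyclohex-1-en-1-olate, R quaternary carbon) | [Li+].CC(C)(C)OC(=O)c1cc([Si](C)(C)C)c(OS(=O)(=O)C(F)(F)F)cc1[C@]1(C)CCC=C([O-])C1C(OC)OC | intermediate
14 | tert-butyl 2-[(1R)-2-(dimethoxymethyl)-1-methyl-3-(trifluoromethanesulfonyloxy)cyclohex-3-en-1-yl]-4-(trifluoromethanesulfonyloxy)-5-(trimethylsilyl)benzoate | CC(C)(C)OC(=O)c1cc([Si](C)(C)C)c(OS(=O)(=O)C(F)(F)F)cc1[C@]1(C)CCC=C(OS(=O)(=O)C(F)(F)F)C1C(OC)OC | intermediate
15 | tert-butyl 2-[(1R)-2-(dimethoxymethyl)-1,3-dimethylcyclohex-3-en-1-yl]-4-(trifluoromethanesulfonyloxy)-5-(trimethylsilyl)benzoate | CC(C)(C)OC(=O)c1cc([Si](C)(C)C)c(OS(=O)(=O)C(F)(F)F)cc1[C@]1(C)CCC=C(C)C1C(OC)OC | intermediate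
16 | (11aR)-7-methoxy-8,11a-dimethyl-5-oxo-3-(trimethylsilyl)-5,7,7a,10,11,11a-hexahydrodibenzo[c,e]oxepin-2-yl trifluoromethanesulfonate (methoxy acylal; epimers at C-7 and C-7a) | CC1=CCC[C@]2(C)C1C(OC)OC(=O)c1cc([Si](C)(C)C)c(OS(=O)(=O)C(F)(F)F)cc12 | intermediate
17 | (11aS)-8,11a-dimethyl-5-oxo-3-(trimethylsilyl)-5,10,11,11a-tetrahydrodibenzo[c,e]oxepin-2-yl trifluoromethanesulfonate | CC1=CCC[C@]2(C)C1=COC(=O)c1cc([Si](C)(C)C)c(OS(=O)(=O)C(F)(F)F)cc12 | intermediate
18 | furan | c1ccoc1 | starting material
19 | (11aS)-2,3-didehydro aryne of the tricyclic dienol lactone | CC1=CCC[C@]2(C)C1=COC(=O)C1=CC#CC=C12 | intermediate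
20 | (11aS)-oxygen-bridged cycloadduct: lactone core with a 1,4-dihydro-1,4-epoxy ring fused at C-2/C-3 (both bridgehead epimers) | CC1=CCC[C@]2(C)C1=COC(=O)c1cc3C4OC(C=C4)c3cc12 | intermediate
21 | (S)-naphthol lactone: ring D 1-naphthol with OH on the carbon bonded to former C-2 | CC1=CCC[C@]2(C)C1=COC(=O)c1cc3cccc(O)c3cc12 | intermediate
22 | (S)-4-methoxy-1-naphthol lactone: OH on the carbon bonded to former C-2, OMe on the carbon bonded to former C-3 | CC1=CCC[C@]2(C)C1=COC(=O)c1cc3c(OC)ccc(O)c3cc12 | intermediate
23 | (S)-para-quinone monoketal: C=O on the carbon bonded to former C-2, C(OMe)2 on the carbon bonded to former C-3 | CC1=CCC[C@]2(C)C1=COC(=O)c1cc3c(cc12)C(=O)C=CC3(OC)OC | intermediate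
24 | hypotaurine (2-aminoethanesulfinic acid) | NCCS(=O)O | starting material
25 | (S)-sulfonyl methoxynaphthol: 22 with a 2-aminoethylsulfonyl group on the ring D carbon next to the OMe-bearing carbon | CC1=CCC[C@]2(C)C1=COC(=O)c1cc3c(OC)c(S(=O)(=O)CCN)cc(O)c3cc12 | intermediate
26 | (S)-sulfonylquinone: naphtho-1,4-quinone lactone with the 2-aminoethylsulfonyl group on the quinone carbon next to the C=O on former C-3 | CC1=CCC[C@]2(C)C1=COC(=O)c1cc3c(cc12)C(=O)C=C(C3=O)S(=O)(=O)CCN | intermediate
27 | (S)-aminohydroquinone: hydroquinone form of the target, thiazine dioxide ring closed | CC1=CCC[C@]2(C)C1=COC(=O)c1cc3c(O)c4c(NCCS4(=O)=O)c(O)c3cc12 | intermediate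
28 | CNP0348176.1, (S)-thiazine dioxide-fused naphthoquinone enol lactone | CC1=CCC[C@]2(C)C1=COC(=O)c1cc3c(cc12)C(=O)C1=C(C3=O)S(=O)(=O)CCN1 | target

**Step count and risks**

Total step count: 14. Longest linear sequence: 14 steps (1 → 28); compounds 8, 18 and 24 are bought.

Steps most likely to fail:

1. Step 5. The aryl group carries an ortho ester, so transmetalation and insertion into the trisubstituted enone may be slow, protodeboronation may take over, and facial selectivity may erode. Fallback, setting out from 6 and coming back at 9: Suzuki–Miyaura coupling of 6 with 3-bromocyclohex-2-en-1-one (Pd(PPh3)4, Na2CO3, dioxane–H2O, 50 °C; the vinyl bromide should react ahead of the hindered aryl triflate) should give tert-butyl 2-(3-oxocyclohex-1-en-1-yl)-4-(trifluoromethanesulfonyloxy)-5-(trimethylsilyl)benzoate F1. The polarity of the quaternary-centre step is then reversed: copper-catalysed asymmetric conjugate addition of AlMe3 (copper thiophene-2-carboxylate, Cu(O2CC4H3S), with a chiral phosphoramidite, Et2O, −30 °C) brings in methyl as the nucleophile, with the ligand enantiomer chosen to give R, and returns to 9.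

2. Step 14. The first addition may lose chemoselectivity between sulfinate and amine, and the enol lactone may suffer aminolysis or hydrolysis during the long one-pot sequence. Fallback, setting out from 21 and coming back at 28: oxidation of 21 with Co(salen) and O2 in MeCN should give the naphtho-1,4-quinone lactone F2. Hypotaurine in EtOH–MeCN–H2O in air then adds to the free quinone in the established thiazine-forming manner and should give 28 together with its thiazine regioisomer F3, to be separated by chromatography.

3. Step 10. The Brønsted acid may cause protodesilylation of the aryl–silicon bond, or the sequence may stop at the acylal. Fallback, setting out from 15 and coming back at 17: Me3SiOTf with 2,6-lutidine (CH2Cl2, 0 °C), then water, cleaves the tert-butyl ester and the acetal without free Brønsted acid and should give the aldehyde acid F4. Ac2O with NaOAc (60 °C) then closes the enol lactone through the mixed anhydride and the dienolate, returning to 17.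

**Further compounds**

F1 | step 5 | tert-butyl 2-(3-oxocyclohex-1-en-1-yl)-4-(trifluoromethanesulfonyloxy)-5-(trimethylsilyl)benzoate | CC(C)(C)OC(=O)c1cc([Si](C)(C)C)c(OS(=O)(=O)C(F)(F)F)cc1C1=CC(=O)CCC1
F2 | step 14 | (S)-naphtho-1,4-quinone lactone (target without the thiazine ring) | CC1=CCC[C@]2(C)C1=COC(=O)c1cc3c(cc12)C(=O)C=CC3=O
F3 | step 14 | (S)-thiazine regioisomer of the target (S next to the C=O on former C-2, N next to the C=O on former C-3) | CC1=CCC[C@]2(C)C1=COC(=O)c1cc3c(cc12)C(=O)C1=C(C3=O)NCCS1(=O)=O
F4 | step 10 | 2-[(1R)-2-formyl-1,3-dimethylcyclohex-3-en-1-yl]-4-(trifluoromethanesulfonyloxy)-5-(trimethylsilyl)benzoic acid | OC(=O)c1cc([Si](C)(C)C)c(OS(=O)(=O)C(F)(F)F)cc1[C@]1(C)CCC=C(C)C1C=O
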